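The flavone is cut at the C4–C4a bond. Ring C is closed last by intramolecular Friedel–Crafts acylation: the activated carboxyl carbon (future C4) of a β-aryloxycinnamic acid attacks C4a of ring A. The step exploits the fact that C4a is flanked by the oxygen-bearing carbons C5 and C8a and lies para to the C7 methoxy group, so it is strongly nucleophilic; the twofold-symmetric 3,5-dimethoxyphenoxy ring makes both ortho carbons identical. The precursor is (Z)-3-[2,5-bis(benzyloxy)-3,4-dimethoxyphenyl]-3-(3,5-dimethoxyphenoxy)acrylic acid, assembled by oxa-Michael addition of 3,5-dimethoxyphenol to a ring B arylpropiolate. A single BCl3 step then frees O5, O2' and O5'.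

Key step: step 8

Remark: 12 and 13 are drawn as the Z isomers expected from anti addition, and the geometry is not critical because step 8 equilibrates it; salts that are only protonated on work-up (the lithium carboxylate in step 7, the boron aryloxides in step 9) are not numbered separately.

Step 1
Reactants: 1 2,3-dimethoxyphenol
Product: 2 2,3-dimethoxy-1,4-benzoquinone
Conditions: (KSO3)2NO (2.2 equiv), KH2PO4, H2O/acetone, rt
Reagents that add atoms: potassium nitrosodisulfonate (Fremy's salt), [K+].[K+].[O]N(S(=O)(=O)[O-])S(=O)(=O)[O-]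
Why: Teuber oxidation, in which the phenoxyl radical is trapped at the free para carbon by a second nitrosodisulfonate radical and loss of imidodisulfonate leaves the para-quinone.

Step 2
Reactants: 2 2,3-dimethoxy-1,4-benzoquinone
Product: 4 1,4-bis(benzyloxy)-2,3-dimethoxybenzene, via 2,3-dimethoxyhydroquinone 3 (not isolated)
Conditions: Na2S2O4, THF/H2O, rt, Ar; then KOH, BnBr, n-Bu4NBr, rt
Reagents that add atoms: benzyl bromide, BrCc1ccccc1
Why: dithionite reduction of the quinone followed in the same flask by Williamson benzylation of the hydroquinone dianion under phase-transfer conditions, so the air-sensitive hydroquinone is never handled.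

Step 3
Reactants: 4 1,4-bis(benzyloxy)-2,3-dimethoxybenzene
Product: 6 2,5-bis(benzyloxy)-3,4-dimethoxybenzaldehyde, via aryl iminium chloride 5 (not isolated)
Conditions: POCl3, DMF, 0 → 75 °C; then aq. NaOAc
Reagents that add atoms: N,N-dimethylformamide, CN(C)C=O; water, O
Why: Vilsmeier–Haack formylation, in which the two free ring positions of 4 are equivalent (each ortho to a benzyloxy and para to a methoxy group) and the iminium formed deactivates the ring against a second attack.

Step 4
Reactants: 6 2,5-bis(benzyloxy)-3,4-dimethoxybenzaldehyde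
Product: 7 1,4-bis(benzyloxy)-5-(2,2-dibromoethenyl)-2,3-dimethoxybenzene
Conditions: CBr4, PPh3, CH2Cl2, 0 °C
Reagents that add atoms: carbon tetrabromide, BrC(Br)(Br)Br
Why: first stage of the Corey–Fuchs sequence, a Wittig-type dibromoolefination of the aryl aldehyde by Ph3P=CBr2.

Step 5
Reactants: 7 1,4-bis(benzyloxy)-5-(2,2-dibromoethenyl)-2,3-dimethoxybenzene; 8 ethyl chloroformate
Product: 10 ethyl 3-[2,5-bis(benzyloxy)-3,4-dimethoxyphenyl]prop-2-ynoate, via lithium arylacetylide 9 (not isolated)
Conditions: n-BuLi (2.1 equiv), THF, −78 °C; then ClCO2Et, −78 → 0 °C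
Reagents that add atoms: none
Why: second stage of the Corey–Fuchs sequence, in which bromine–lithium exchange, Fritsch–Buttenberg–Wiechell 1,2-shift and deprotonation give the lithium acetylide, which is C-acylated by the chloroformate.

Step 6
Reactants: 10 ethyl 3-[2,5-bis(benzyloxy)-3,4-dimethoxyphenyl]prop-2-ynoate; 11 3,5-dimethoxyphenol
Product: 12 ethyl (Z)-3-[2,5-bis(benzyloxy)-3,4-dimethoxyphenyl]-3-(3,5-dimethoxyphenoxy)prop-2-enoate
Conditions: K2CO3 (0.5 equiv), DMF, 80 °C
Reagents that add atoms: none
Why: oxa-Michael addition of the phenoxide oxygen to the β-carbon of the alkynoate, where anti addition should place the aryloxy group cis to the ester (Z).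

Step 7
Reactants: 12 ethyl (Z)-3-[2,5-bis(benzyloxy)-3,4-dimethoxyphenyl]-3-(3,5-dimethoxyphenoxy)prop-2-enoate
Product: 13 (Z)-3-[2,5-bis(benzyloxy)-3,4-dimethoxyphenyl]-3-(3,5-dimethoxyphenoxy)prop-2-enoic acid
Conditions: LiOH·H2O, THF/MeOH/H2O, 40 °C; then 1 M HCl, 0 °C, pH 3
Reagents that add atoms: lithium hydroxide, [Li+].[OH-]
Why: ester saponification by acyl–oxygen cleavage, which benzyl, methyl and enol ether groups tolerate, followed by mild acidification that leaves the β-aryloxy acrylic acid intact.

Step 8
Reactants: 13 (Z)-3-[2,5-bis(benzyloxy)-3,4-dimethoxyphenyl]-3-(3,5-dimethoxyphenoxy)prop-2-enoic acid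
Product: 15 2-[2,5-bis(benzyloxy)-3,4-dimethoxyphenyl]-5,7-dimethoxy-4H-chromen-4-one, via mixed trifluoroacetic anhydride 14 (not isolated)
Conditions: (CF3CO)2O (3 equiv), CH2Cl2, 0 °C → rt
Reagents that add atoms: none
Why: Trifluoroacetic anhydride converts the acid into the acyl trifluoroacetate 14, whose carbonyl carbon (in the limit a vinylogous acylium ion stabilised by the β-aryloxy oxygen) is attacked by C4a of the phenoxy ring, and loss of the C4a proton from the arenium ion restores ring A and leaves the C4 ketone. The closest known reaction is the Ruhemann flavone synthesis, an intramolecular Friedel–Crafts acylation of a β-aryloxycinnamic acid. Ring C closes in a six-membered exo-trig mode at the acyl carbon, the C=O staying outside the new ring. No stereocentre is formed. Regioselectivity is secured by the twofold symmetry of the 3,5-dimethoxyphenoxy ring (both ortho carbons are the same, each ortho and para to a methoxy group), and selectivity over ring B by the fact that attack by C6' would need a strained five-membered indenone closure from a less activated carbon. The liberated trifluoroacetic acid equilibrates the alkene geometry through the ketene-like resonance form of the activated acyl group, so any E isomer is drawn through the Z form, while the medium stays mild enough to leave the benzyl ethers in place.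

Step 9
Reactants: 15 2-[2,5-bis(benzyloxy)-3,4-dimethoxyphenyl]-5,7-dimethoxy-4H-chromen-4-one
Product: 16 2-(2,5-dihydroxy-3,4-dimethoxyphenyl)-5-hydroxy-7-methoxy-4H-chromen-4-one
Conditions: BCl3 (6 equiv), C6HMe5 (6 equiv), CH2Cl2, −78 → 0 °C; then H2O
Reagents that add atoms: none
Why: BCl3 cleaves the two aryl benzyl ethers at low temperature with pentamethylbenzene trapping the benzyl cations, and on warming removes the 5-O-methyl group through its six-membered boron chelate with the C4 carbonyl (chelation-controlled demethylation), while the unchelated methyl ethers at C7, C3' and C4' should persist.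

Compound list
1 | 2,3-dimethoxyphenol | COc1cccc(O)c1OC | starting material
2 | 2,3-dimethoxy-1,4-benzoquinone | COC1=C(OC)C(=O)C=CC1=O | intermediate
3 | 2,3-dimethoxybenzene-1,4-diol (formed in the flask, not isolated) | COc1c(O)ccc(O)c1OC | intermediate
4 | 1,4-bis(benzyloxy)-2,3-dimethoxybenzene | COc1c(OCc2ccccc2)ccc(OCc2ccccc2)c1OC | intermediate
5 | N-{[2,5-bis(benzyloxy)-3,4-dimethoxyphenyl]methylidene}-N-methylmethanaminium chloride (formed in the flask, not isolated) | C[N+](C)=Cc1cc(OCc2ccccc2)c(OC)c(OC)c1OCc1ccccc1.[Cl-] | intermediate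
6 | 2,5-bis(benzyloxy)-3,4-dimethoxybenzaldehyde | O=Cc1cc(OCc2ccccc2)c(OC)c(OC)c1OCc1ccccc1 | intermediate
7 | 1,4-bis(benzyloxy)-5-(2,2-dibromoethenyl)-2,3-dimethoxybenzene | BrC(Br)=Cc1cc(OCc2ccccc2)c(OC)c(OC)c1OCc1ccccc1 | intermediate
8 | ethyl chloroformate | CCOC(Cl)=O | starting material
9 | lithium [2,5-bis(benzyloxy)-3,4-dimethoxyphenyl]acetylide (formed in the flask, not isolated) | [Li]C#Cc1cc(OCc2ccccc2)c(OC)c(OC)c1OCc1ccccc1 | intermediate
10 | ethyl 3-[2,5-bis(benzyloxy)-3,4-dimethoxyphenyl]prop-2-ynoate | CCOC(=O)C#Cc1cc(OCc2ccccc2)c(OC)c(OC)c1OCc1ccccc1 | intermediate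
11 | 3,5-dimethoxyphenol | COc1cc(O)cc(OC)c1 | starting material
12 | ethyl (Z)-3-[2,5-bis(benzyloxy)-3,4-dimethoxyphenyl]-3-(3,5-dimethoxyphenoxy)prop-2-enoate (ester cis to the aryloxy group) | CCOC(=O)/C=C(\Oc1cc(OC)cc(OC)c1)c1cc(OCc2ccccc2)c(OC)c(OC)c1OCc1ccccc1 | intermediate
13 | (Z)-3-[2,5-bis(benzyloxy)-3,4-dimethoxyphenyl]-3-(3,5-dimethoxyphenoxy)prop-2-enoic acid (carboxyl cis to the aryloxy group) | OC(=O)/C=C(\Oc1cc(OC)cc(OC)c1)c1cc(OCc2ccccc2)c(OC)c(OC)c1OCc1ccccc1 | intermediate
14 | (Z)-3-[2,5-bis(benzyloxy)-3,4-dimethoxyphenyl]-3-(3,5-dimethoxyphenoxy)prop-2-enoic trifluoroacetic anhydride (formed in the flask, not isolated) | O=C(OC(=O)C(F)(F)F)/C=C(\Oc1cc(OC)cc(OC)c1)c1cc(OCc2ccccc2)c(OC)c(OC)c1OCc1ccccc1 | intermediate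
15 | 2-[2,5-bis(benzyloxy)-3,4-dimethoxyphenyl]-5,7-dimethoxy-4H-chromen-4-one | COc1cc(OC)c2c(=O)cc(-c3cc(OCc4ccccc4)c(OC)c(OC)c3OCc3ccccc3)oc2c1 | intermediate
16 | 2-(2,5-dihydroxy-3,4-dimethoxyphenyl)-5-hydroxy-7-methoxy-4H-chromen-4-one | COc1cc(O)c2c(=O)cc(-c3cc(O)c(OC)c(OC)c3O)oc2c1 | target

Total step count: 9 steps.
Longest linear sequence: 9 steps, from 1 to 16; 8 and 11 are purchased and enter in steps 5 and 6.

Steps most likely to fail

Step 8. The acidic acylating medium may cause loss or migration of benzyl groups. In particular, the 2'-benzyloxy oxygen of the E-configured acid could attack the activated acyl group and lose benzyl, giving a lactone. The acylation itself may also be sluggish, because the aryloxy oxygen is conjugated to the acyl group. The fallback sets out from aldehyde 6 and builds the flavone by the chalcone route. Claisen–Schmidt condensation of 6 with commercial 1-(2-hydroxy-4,6-dimethoxyphenyl)ethanone (KOH, EtOH, rt) should give (E)-3-[2,5-bis(benzyloxy)-3,4-dimethoxyphenyl]-1-(2-hydroxy-4,6-dimethoxyphenyl)prop-2-en-1-one F1. Oxidative cyclisation of F1 with catalytic I2 in DMSO at 120 °C (intramolecular oxa-Michael addition, then dehydrogenation) returns to the route at flavone 15.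

Step 6. Conjugate addition may be slow because the alkynoate is deactivated by its electron-rich, ortho-substituted aryl group. At the temperature then needed, C-alkylation of the ambident phloroglucinol-type phenoxide or ester cleavage could compete. The fallback sets out from alkynoate 10. Hydroiodination with NaI in AcOH at 80 °C (anti addition) should give ethyl (Z)-3-[2,5-bis(benzyloxy)-3,4-dimethoxyphenyl]-3-iodoprop-2-enoate F2. Ullmann-type vinyl C–O coupling of F2 with phenol 11 (CuI, N,N-dimethylglycine, Cs2CO3, dioxane, 90 °C), which proceeds with retention of alkene geometry, returns to the route at ester 12.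

Step 9. Two things may go wrong: over-demethylation of the flanked 3'- and 4'-methoxy groups that sit next to the boron aryloxides, and C-benzylation of ring A by benzyl cations that escape the scavenger. The fallback sets out from flavone 15 and separates the two deprotections. Hydrogenolysis (H2, 1 atm, Pd/C, EtOAc/MeOH, rt) should give 2-(2,5-dihydroxy-3,4-dimethoxyphenyl)-5,7-dimethoxy-4H-chromen-4-one F3 without any benzyl cation being formed. Chelation-controlled 5-O-demethylation of F3 with AlCl3 in MeCN at rt returns to the route at target 16.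

Further compounds
F1 | step 8 | (E)-3-[2,5-bis(benzyloxy)-3,4-dimethoxyphenyl]-1-(2-hydroxy-4,6-dimethoxyphenyl)prop-2-en-1-one | COc1cc(O)c(C(=O)/C=C/c2cc(OCc3ccccc3)c(OC)c(OC)c2OCc2ccccc2)c(OC)c1
F2 | step 6 | ethyl (Z)-3-[2,5-bis(benzyloxy)-3,4-dimethoxyphenyl]-3-iodoprop-2-enoate | CCOC(=O)/C=C(\I)c1cc(OCc2ccccc2)c(OC)c(OC)c1OCc1ccccc1
F3 | step 9 | 2-(2,5-dihydroxy-3,4-dimethoxyphenyl)-5,7-dimethoxy-4H-chromen-4-one | COc1cc(OC)c2c(=O)cc(-c3cc(O)c(OC)c(OC)c3O)oc2c1
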